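Both benzene rings (A and B) are assembled de novo around the carbon that becomes the carbonyl group. In each ring C1, which carries that carbon, is flanked by the C2 hydroxyl and the C6 methoxyl. A vinylketene–alkoxyalkyne benzannulation delivers precisely this arrangement: the ketene oxygen ends as OH and the alkyne oxygen as OMe, while C3-Me, C4-OMe and C5-H arrive with a cyclobutenone. Cutting C1–C2 and C5–C6 in both rings gives the skipped diyne MeOC≡C–CH(OTBS)–C≡COMe and two molecules of 3-methoxy-4-methylcyclobutenone. One heating operation makes four C–C bonds and both arenes. Methoxyacetylene supplies all four methoxy groups; one DDQ oxidation finishes the ketone.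

Key step: step 4

Remark on the chemistry: ring atoms are numbered C1 (bearing the central carbon) to C6; in the annulation cyclobutenone C1, C4, C3 and C2 become ring C2, C3, C4 and C5 and the two alkyne carbons become C1 and C6; the cyclobutenone is used as the racemate because its stereocentre is erased on ring opening, and the target is achiral.

Step 1
Reactants: 1 chloroacetaldehyde dimethyl acetal (2-chloro-1,1-dimethoxyethane)
Product: 3 methoxyacetylene (methoxyethyne), via sodium methoxyacetylide 2 (not isolated)
Conditions: NaNH2 (3.2 equiv), liq. NH3, –33 °C; NH3 evaporated; cold sat. aq NaCl, –70 °C → rt; distilled into a –78 °C trap and kept cold as stock solutions in THF and Et2O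
Reagents that add atoms: none
Why: Twofold base-induced β-elimination (methanol, then HCl) of an α-chloroacetal with excess NaNH2 is the standard preparation of terminal alkoxyacetylenes, and the third equivalent of base parks the volatile product as its sodium salt until the cold aqueous quench.

Step 2
Reactants: 3 methoxyacetylene; 4 ethyl formate; 5 tert-butyldimethylsilyl chloride
Product: 9 3-(tert-butyldimethylsilyloxy)-1,5-dimethoxypenta-1,4-diyne, via lithium methoxyacetylide 6 (not isolated), via 3-methoxyprop-2-ynal 7 (not isolated), via lithium diynolate 8 (not isolated)
Conditions: 3 (2.1 equiv), n-BuLi (2.05 equiv), THF, –78 °C; 4 (1.0 equiv), –78 → 0 °C; imidazole (1 equiv), 5 (2.4 equiv), DMF, 0 °C → rt; aq NaHCO3 work-up; Et3N-deactivated silica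
Reagents that add atoms: tert-butyldimethylsilyl chloride (5), CC(C)(C)[Si](C)(C)Cl
Why: Double 1,2-addition of a lithium acetylide to a formate ester (addition, collapse to ynal 7, second addition) is the usual entry to symmetrical penta-1,4-diyn-3-ols, and imidazole-mediated O-silylation of alkoxide 8 in the same flask keeps the medium basic, so that the free bis(alkoxyethynyl)carbinol, which is prone to acid-triggered Meyer–Schuster rearrangement, never has to be isolated.

Step 3
Reactants: 3 methoxyacetylene; 10 propionyl chloride
Product: 12 rac-3-methoxy-4-methylcyclobut-2-en-1-one, via methylketene 11 (not isolated)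
Conditions: 3 (1.3 equiv), Et3N (1.2 equiv), Et2O, 0 °C, dry-ice condenser; 10 (1.0 equiv) by syringe pump; → rt; filtration, cold concentration, bulb-to-bulb distillation
Reagents that add atoms: none
Why: Ketene–ynol ether [2+2] cycloaddition: methylketene 11, released by dehydrochlorination, is attacked at its carbonyl carbon by the nucleophilic terminal carbon of 3, so the methoxy-bearing carbon closes onto CHMe and only the 3-methoxy-4-methyl isomer should form, as a racemate whose stereocentre is lost in the next step.

Step 4
Reactants: 9 3-(tert-butyldimethylsilyloxy)-1,5-dimethoxypenta-1,4-diyne; 12 rac-3-methoxy-4-methylcyclobut-2-en-1-one (two equivalents incorporated, three used)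
Product: 17 bis(2-hydroxy-4,6-dimethoxy-3-methylphenyl)methyl tert-butyldimethylsilyl ether, via vinylketene 13 (not isolated), via alkenylcyclobutenone 14 (not isolated), via dienylketene 15 (not isolated), via monophenol 16 (not isolated)
Conditions: 12 (3 equiv), toluene, base-washed sealed tube, Ar, staged heating 80 → 120 °C; then K2CO3, MeOH, rt; Et3N-deactivated silica
Reagents that add atoms: none
Why: Danheiser benzannulation, run at both triple bonds of 9: reversible conrotatory four-electron opening of 12 (its C1–C4 bond cleaved, methyl turning outward) gives vinylketene 13, which adds [2+2] to one ynol ether to give 14, and a second four-electron opening, productive when the alkenyl group turns inward, gives dienylketene 15. Each benzene ring is closed by a thermal disrotatory six-electron electrocyclisation of its dienylketene, which re-forms C2–C3, followed by keto–enol tautomerisation, first to 16 and, after the same events at the second alkyne, to 17. The closest known reaction type is exactly this annulation of cyclobutenones with 1-alkoxyalkynes, and the opening of a 3-alkoxycyclobutenone is already part of every such cascade; the only extension is that two alkynes, insulated from each other by an sp3 carbon, must each react once. The selectivity needed is the regiochemistry of each ketene–alkyne [2+2], and it is secured by the methoxy donor, which makes the carbinol-bearing alkyne carbon the nucleophilic end, so that it bonds to the ketene carbonyl carbon (C1–C2) while the oxygenated carbon bonds to the ketene α-carbon (C5–C6) and C1 ends between OH and OMe. No stereocentre remains to be controlled, because those of 12, 14 and 16 vanish on ring opening, on aromatisation and when the two aryl groups become identical. Methyl ynol ethers lack the β-hydrogen needed for retro-ene fragmentation and so tolerate the temperature, the excess of 12 covers vinylketene lost to side reactions, and the carbonate–methanol treatment releases any phenol that was acylated by the ketene.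

Step 5
Reactants: 17 bis(2-hydroxy-4,6-dimethoxy-3-methylphenyl)methyl tert-butyldimethylsilyl ether
Product: 19 2,2'-dihydroxy-4,4',6,6'-tetramethoxy-3,3'-dimethylbenzophenone (target), via silyloxocarbenium ion 18 (not isolated)
Conditions: DDQ (2,3-dichloro-5,6-dicyano-1,4-benzoquinone, 1.2 equiv), CH2Cl2, pH 7 phosphate buffer, 0 °C
Reagents that add atoms: none
Why: Oxidative deprotection of an electron-rich benzylic silyl ether with DDQ: hydride abstraction from the benzhydrylic C–H, activated by six oxygen donors and the α-silyloxy group, gives ion 18, which hands its silyl group to water, so the ketone is reached without liberating the ionisation-prone free benzhydrol and is then shielded from further oxidation by its carbonyl group.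

Compound list
1 | chloroacetaldehyde dimethyl acetal (2-chloro-1,1-dimethoxyethane) | COC(CCl)OC | starting material
2 | sodium methoxyacetylide | COC#[C-].[Na+] | intermediate
3 | methoxyacetylene (methoxyethyne) | COC#C | intermediate
4 | ethyl formate | CCOC=O | starting material
5 | tert-butyldimethylsilyl chloride | CC(C)(C)[Si](C)(C)Cl | starting material
6 | lithium methoxyacetylide | COC#[C-].[Li+] | intermediate
7 | 3-methoxyprop-2-ynal | COC#CC=O | intermediate
8 | lithium 1,5-dimethoxypenta-1,4-diyn-3-olate | COC#CC([O-])C#COC.[Li+] | intermediate
9 | 3-(tert-butyldimethylsilyloxy)-1,5-dimethoxypenta-1,4-diyne | COC#CC(O[Si](C)(C)C(C)(C)C)C#COC | intermediate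
10 | propionyl chloride | CCC(=O)Cl | starting material
11 | methylketene (prop-1-en-1-one) | CC=C=O | intermediate
12 | rac-3-methoxy-4-methylcyclobut-2-en-1-one | COC1=CC(=O)C1C | intermediate
13 | (Z)-3-methoxypenta-1,3-dien-1-one (vinylketene, methyl trans to the ketene chain) | C/C=C(/C=C=O)OC | intermediate
14 | 2-[1-(tert-butyldimethylsilyloxy)-3-methoxyprop-2-yn-1-yl]-3-methoxy-4-[(Z)-1-methoxyprop-1-en-1-yl]cyclobut-2-en-1-one (racemic diastereomer mixture) | O=C1C(C(O[Si](C)(C)C(C)(C)C)C#COC)=C(OC)C1/C(OC)=C/C | intermediate
15 | (3E,5Z)-2-[1-(tert-butyldimethylsilyloxy)-3-methoxyprop-2-yn-1-yl]-3,5-dimethoxyhepta-1,3,5-trien-1-one (racemic) | O=C=C(C(O[Si](C)(C)C(C)(C)C)C#COC)/C(OC)=C\C(OC)=C\C | intermediate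
16 | rac-2-[1-(tert-butyldimethylsilyloxy)-3-methoxyprop-2-yn-1-yl]-3,5-dimethoxy-6-methylphenol | COC#CC(O[Si](C)(C)C(C)(C)C)c1c(OC)cc(OC)c(C)c1O | intermediate
17 | bis(2-hydroxy-4,6-dimethoxy-3-methylphenyl)methyl tert-butyldimethylsilyl ether | COc1cc(OC)c(C(O[Si](C)(C)C(C)(C)C)c2c(OC)cc(OC)c(C)c2O)c(O)c1C | intermediate
18 | [bis(2-hydroxy-4,6-dimethoxy-3-methylphenyl)methylidene](tert-butyldimethylsilyl)oxonium (silyloxocarbenium ion) | COc1cc(OC)c(C(=[O+][Si](C)(C)C(C)(C)C)c2c(OC)cc(OC)c(C)c2O)c(O)c1C | intermediate
19 | 2,2'-dihydroxy-4,4',6,6'-tetramethoxy-3,3'-dimethylbenzophenone | COc1cc(OC)c(C(=O)c2c(OC)cc(OC)c(C)c2O)c(O)c1C | target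

Total step count: 5. Longest linear sequence: 4 steps (1 → 3 → 9 → 17 → 19; the branch through 12 is equally long).

Steps most likely to fail

Step 4.
- The sequence may stall after the first ring, because the remaining triple bond is shielded by the new 2,6-disubstituted aryl group and the silyl ether.
- The freshly liberated phenol may add across the neighbouring ynol ether or intercept vinylketene.
- Silanol may be lost thermally from the o-hydroxybenzhydryl ether.
- Opening of 12 with the methyl turned inward may drain vinylketene through a 1,5-hydrogen shift.

The fallback sets out from 12 and 3 and comes back at 19. It introduces the central carbon after ring construction instead of before. A single benzannulation of 12 with methoxyacetylene 3 (toluene, sealed tube) should give 3,5-dimethoxy-2-methylphenol F1, whose only free ortho position lies between OH and OMe. Deprotonation with EtMgBr gives bromomagnesium 3,5-dimethoxy-2-methylphenoxide F2. F2 condenses with half an equivalent of paraformaldehyde in hot toluene through a magnesium chelate, strictly ortho to oxygen, to give bis(2-hydroxy-4,6-dimethoxy-3-methylphenyl)methane F3. Twofold benzylic dehydrogenation of F3 with DDQ in aqueous dioxane then leads to 19.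

Step 3.
- Dimerisation of methylketene may outrun the cycloaddition.
- The low-boiling alkyne may escape.
- The ammonium salt may deliver HCl to the ynol ether.

The fallback sets out from 3 and comes back at 12. 2-Chloropropanoyl chloride and Et3N release chloro(methyl)ketene F4, a more electrophilic and less dimerisation-prone ketenophile partner. It should add to 3 with the same regiochemistry to give rac-4-chloro-3-methoxy-4-methylcyclobut-2-en-1-one F5. Reductive dechlorination with Zn, AcOH and TMEDA in MeOH returns 12.

Step 5.
- Dehydrogenation at the C3 methyl groups may compete.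
- The electron-rich phenol rings may be oxidised.
- The silyl group may move to a phenol oxygen instead of being hydrolysed.

The fallback sets out from 17 and comes back at 19. It separates deprotection from oxidation. Bu4NF in THF at 0 °C with a neutral work-up gives bis(2-hydroxy-4,6-dimethoxy-3-methylphenyl)methanol F6. F6 is not stored but is oxidised at once with activated MnO2 in CH2Cl2, a heterogeneous oxidant selective for benzylic alcohols.

Further compounds
F1 | step 4 | 3,5-dimethoxy-2-methylphenol | COc1cc(O)c(C)c(OC)c1
F2 | step 4 | bromomagnesium 3,5-dimethoxy-2-methylphenoxide | COc1cc(O[Mg]Br)c(C)c(OC)c1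
F3 | step 4 | bis(2-hydroxy-4,6-dimethoxy-3-methylphenyl)methane | COc1cc(OC)c(Cc2c(OC)cc(OC)c(C)c2O)c(O)c1C
F4 | step 3 | chloro(methyl)ketene (2-chloroprop-1-en-1-one) | CC(Cl)=C=O
F5 | step 3 | rac-4-chloro-3-methoxy-4-methylcyclobut-2-en-1-one | COC1=CC(=O)C1(C)Cl
F6 | step 5 | bis(2-hydroxy-4,6-dimethoxy-3-methylphenyl)methanol | COc1cc(OC)c(C(O)c2c(OC)cc(OC)c(C)c2O)c(O)c1C
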